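The runs are simulated with constants of no real substance, noise included.

A curve that flattens tempts us to stretch it along the logarithm of time, but its late gains are small beside the scatter of the readings. So we count doublings of the clock and ask what each one adds.

the same everywhere: free catalyst 0.0200 M

| flask | starting material | reagent | product | time |
|---|---|---|---|---|
| amber | 1.00 M | 1.10 M |  |  |
| blue | 0.400 M | 0.500 M |  |  |
| red | 2.00 M | 1.10 M |  |  |
| violet | 1.00 M | 1.10 M | 0.500 M |  |
| grey | 1.00 M | 1.10 M |  | 48 h |

| run | time / h | [product] / M |
|---|---|---|
| amber run | 0.91 | 0.132 |
| amber run | 2.8 | 0.192 |
| amber run | 5.3 | 0.253 |
| amber run | 8.4 | 0.290 |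
| amber run | 12 | 0.277 |
| amber run | 16 | 0.301 |
| blue run | 0.91 | 0.031 |
| blue run | 2.8 | 0.065 |
| blue run | 5.3 | 0.086 |
| blue run | 8.4 | 0.105 |
| blue run | 12 | 0.105 |
| blue run | 16 | 0.110 |
| red run | 0.91 | 0.187 |
| red run | 2.8 | 0.285 |
| red run | 5.3 | 0.319 |
| red run | 8.4 | 0.353 |
| red run | 12 | 0.370 |
| red run | 16 | 0.388 |
| violet run | 0.91 | 0.618 |
| violet run | 2.8 | 0.698 |
| violet run | 5.3 | 0.746 |
| violet run | 8.4 | 0.779 |
| violet run | 12 | 0.782 |
| violet run | 16 | 0.806 |

(each reading ± 0.01 M)

1. apparent order in [starting material] of the starting rate, round the charge of the amber run (the rate where two percent of its starting material have turned into product) (one fixed amount of product, the same in the runs compared)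
2. apparent order in [reagent] of the starting rate, round the charge of the amber run (the rate where two percent of its starting material have turned into product)
3. product in the grey run at 48 h, as a share of the starting material charged
4. which of these the readings show (the product speeds the reaction / two substrates go astray together / the product kills the catalyst)

- Overall: starting material + reagent -> product, with free catalyst as catalyst.
- Constant volume, constant temperature.
- "The second partner" is reagent.
- An order is taken over about fifteen percent of the charge, up and down.

Less its charged product, the violet run stands at 0.306 M at 16 h, and the amber run at 0.301 M. Within the scatter of 0.01 M, added product shows no effect on the gain at that time, which counts against both answers about product. The red run, with twice the starting material of the amber run, has turned 19.4% of its charge at 16 h, less than the 30.1% of the amber run. A loss that pairs up starting material fits that drop, so we choose two substrates going astray together.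

We make no hand estimate of the two orders and leave them to the forecast.

For the grey run we average the amber and violet gains, since both have its charge of starting material and reagent. From 2.8 h to 5.3 h they add 0.0592 M per doubling. From 8.4 h to 16 h they add 0.0204 M. This last figure is our doubling gain, the product added while the clock doubles. The two windows lie 1.58 doublings apart, so each doubling keeps a factor of 0.511 of the gain before it, about half. The mean product at 16 h is 0.303 M, and 48 h lies 1.58 doublings further on. The shrinking gains add 0.0140 M, so we commit to 0.317 M, or 31.7% of the charge.

The weak link is that factor, since a mean gain carries a scatter of 0.01 M, about half of the doubling gain. We therefore reforge it by letting the gain not shrink at all, which gives 33.6%.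

The forecast gives 1.02 and 1.25 for the orders, 37% for the grey run, and "two substrates go astray together". For the yield it argues by “Extrapolating from 0.30 M at 16 h”, and its share stands above ours.

The simulation gives 1.0, 1.1, 30.9% and "two substrates go astray together".

    2 free catalyst ⇌ catalyst dimer, settled at all times (734.0 M⁻¹)
    free catalyst + starting material + reagent → product + free catalyst (61.56 M⁻² h⁻¹)
    2 starting material → homo dimer (0.6624 M⁻¹ h⁻¹)

The forecast's yield lies 6.1 percentage points above the grey run, which ends 0.00501 M past our mean at 16 h, about a quarter of the doubling gain. The grey run stands low at 48 h because of the path from two starting material to homo dimer. With that path taken away, the same flask gives 94.9% instead of 30.9%. That gap of 64 points equals 31.4 doubling gains.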